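## Structural features

The target, [(1S,5R,6S)-6-acetoxy-5-benzoyloxy-1-hydroxy-2-oxocyclohex-3-en-1-yl]methyl benzoate, has a single carbocycle, a cyclohexenone; the only other rings are the phenyl groups of the two benzoates. The ring is numbered here C1 (tertiary carbinol carrying the exocyclic C7H2OBz), C2 (OAc), C3 (OBz), C4=C5 and C6 (ketone). The three stereocentres C1 (S), C2 (S) and C3 (R) are contiguous: the C1 hydroxyl and the C2 acetoxy group are cis, and the C3 benzoate is trans to both. C1 is fully substituted, whereas C2 and C3 are secondary. Four oxygens on neighbouring carbons must be told apart (free O1–H, acetate on O2, benzoates on O3 and O7), so acyl migration is a standing risk. The C3 benzoate is γ to the ketone through C4=C5 and the C2 acetate is β to C3; base can therefore deprotonate C3 vinylogously and expel acetate on the way to an arene, which makes the enone the most fragile part. The real difficulty is to set the fully substituted C1 cis to C2 and trans to C3 in enantiopure form while keeping the oxygens differentiated. The route exploits the C1/C2 cis-diol with one tertiary oxygen: it is the retron of a ketone–aldehyde pinacol coupling across C1–C2, and the oxygens on C3 and C6 (C6 is a carbinol until the last step) can steer that coupling.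

## Logic of the disconnections

28 ⇒ 27 ⇒ 26. No skeletal bond is cut: the C6 carbonyl is traced to an allylic carbinol and this to a silyl ether. The base-labile γ-acyloxy enone is thus uncovered in the last operation, and every earlier intermediate is a robust protected cyclohexenol. The forward steps must remove one hindered silyl group without shifting an ester, and oxidise a secondary alcohol next to a free tertiary one without cleaving the glycol.

26 ⇒ 24 + 25, 24 ⇒ 23. The O3–acyl and O7–acyl bonds are cut, then both free hydroxyls are traced to 4-methoxybenzyl ethers. Esters cannot flank the carbonyls in the reductive ring closure, so both future benzoates travel as one kind of ether and are exchanged together, which takes two equivalents of the acyl chloride in one operation. The oxidative ether cleavage must stop at the allylic alcohol and must not tie O7 to the free O1–H; the acylation must leave the tertiary hydroxyl alone.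

23 ⇒ 22 ⇒ 21 ⇒ 20. The C4=C5 π bond is traced to two C–O bonds (thionocarbonate, diol, acetonide). A cis-diol at C4/C5 is what a hexose supplies, and the dioxolane folds the open chain for ring closure, so the alkene carbons become ordinary sugar stereocentres. The forward steps need a stereospecific syn-elimination and an acetal hydrolysis that spares two benzylic ethers, a silyl ether and an acetate.

20 ⇒ 19. The O2–acetyl bond is cut. Directly after ring formation O2–H is the only unhindered free hydroxyl, so no extra protection is needed; the acetylation must discriminate secondary from tertiary.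

19 ⇒ 18. The C1–C2 ring bond is cut between the two carbinol carbons, opening the carbocycle to an acyclic 1,6-keto aldehyde. Both carbons are electrophilic, so only a reductive coupling can join them. The gain is the ring and two stereocentres in one step; what remains is a linear chain whose four stereocentres are those of D-galactose C2–C5. The ketyl coupling must outrun C–O cleavage α to the carbonyls and must deliver the diol cis and anti to O3 and O6.

18 ⇒ 17 ⇒ 16 ⇒ 15. The aldehyde is traced through a diol to a terminal C1=C1′ alkene, and the ketone to a carbinol. The epimerisable α-alkoxy aldehyde then exists for one step only, and the vinyl group is an inert mask during the organolithium chemistry. The alkene cleavage must leave the electron-rich benzyl ethers intact, and the alcohol oxidation must not epimerise C5.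

15 ⇒ 11 + 14, 14 ⇒ 13 ⇒ 12 + 5. The C6–C7 bond is cut to an aldehyde and an α-alkoxy carbanion, which comes from a stannane made by O-alkylation. C7 arrives already carrying the ether that later becomes the O7 benzoate. The configuration at C6 is irrelevant because the carbinol is oxidised. The addition must run cold enough to prevent silyl migration.

11 ⇒ 10 ⇒ 9 ⇒ 8. No C–C bond is cut; O5 and O6 are differentiated. Silylating both and freeing the primary one makes the result independent of any silyl shift in the preceding step.

8 ⇒ 7 ⇒ 6. The C1=C1′ bond is cut (olefination of a lactol) and the ring O5–C1 bond is restored; the lactol comes from a thioglycoside. The pyranose ring has served as the protecting group of O5, and opening it by olefination masks C1 and frees O5 in one operation. The olefination must not epimerise or β-eliminate the 2-alkoxy aldehyde, and the glycoside hydrolysis must be neutral.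

6 ⇒ 4 + 5, 4 ⇒ 3 ⇒ 1. The O2–benzyl, O6–silyl and acetonide C–O bonds are cut. On the pyranoside O3/O4 are the only cis-vicinal pair, so the acetonide is regioselective. In an open-chain galactose derivative the threo 2,3- and 4,5-diols would give the favoured trans-dioxolanes instead, which is why the chain is kept cyclic until this protection is in place.

## Other disconnections considered

Alternative 1: The C2–O and C3–O bonds are traced to an epoxide, and this to one of the two enantiotopic alkenes of the achiral, Birch-derived dienol A1. The forward key step is a hydroxyl-directed asymmetric epoxidation (Ti(OiPr)4 with diethyl tartrate, or VO(OiPr)3 with a chiral bishydroxamic acid, and tert-butyl hydroperoxide) giving the syn epoxy alcohol A2.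
- In favour: the carbocycle and the C7 benzoate are present from the start. One catalyst-controlled step sets C1 and C2, and a trans opening of the epoxide at C3 by benzoate would set C3.
- Against: tertiary bis-allylic alcohols are poor substrates for titanium–tartrate epoxidation, and the catalyst must distinguish two alkenes that differ only through the C1 substituents. Epoxide opening must be regioselective at C3 in the presence of a participating C7 benzoate. The C4 methylene and C5=C6 alkene must still be converted into the C4=C5–C6=O enone by an allylic oxidation with transposition.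
- Comparison: on step economy this alternative is clearly better than the chosen plan, and it needs no protecting-group exchange, which is also better. On absolute configuration the chosen plan is safer, because it draws on the chiral pool and a matched substrate-controlled ring closure instead of an enantioselectivity that cannot be guaranteed for this substrate class.

Alternative 2: The C5–C6 bond is cut; the precursor is the manno-configured, 2-C-branched γ-lactone A3 carrying a 2-(phenylsulfinyl)ethyl chain on C3. LiN(iPr)2 forms the α-sulfinyl carbanion at C5, which acylates at the lactone carbonyl C6. Collapse of the bicyclic tetrahedral intermediate breaks the acyl C6–O bond, so O3 stays on C3 as the alkoxide. Warming then expels the sulfenic acid by syn-elimination to give C4=C5 and the hydroxy enone A4.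
- In favour: all three stereocentres come from the sugar and none is made in the ring closure, which is better than the chosen plan on stereochemical risk at the key step. The enone oxidation level and the free C3–OH arrive directly, so neither a Corey–Winter sequence nor a late oxidation is needed; this is also better.
- Against: the carbanion must attack a carbonyl flanked by the fully substituted C1 through a strained oxabicyclic intermediate. The β-keto sulfoxide and the enone are exposed to strong base. The remaining steps (O3 benzoylation, acetonide removal, O2 acetylation, silyl-to-benzoate exchange at O7) all run on the fragile enone, whereas the chosen plan keeps the enone masked to the end.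
- Comparison: both plans take their configuration from the chiral pool (equal). The alternative is probably shorter. The chosen plan is the more conservative in how it handles the sensitive functionality.

Alternative 3: The C3–C4 bond is cut; the precursor is the (Z)-β-iodo enone aldehyde A5 with the C1/C2 acetonide and the C7 benzoate in place. CrCl2 with catalytic NiCl2 (vinyl iodide activated by zerovalent nickel, transmetalation to a trivalent vinylchromium species) adds C4 to the C3 aldehyde and closes the ring to the hydroxy enone A6.
- In favour: the Nozaki–Hiyama–Kishi reaction is selective for aldehydes and tolerates the ketone and the ester, so the O7 benzoate need not be exchanged, which is better than the chosen plan. A6 needs only benzoylation, acetonide removal and O2 acetylation.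
- Against: C3 is created in the ring closure under substrate control alone, and the required trans relationship to O2 is not assured; the chosen plan takes C3 intact from galactose. The (Z)-iodo enone can isomerise or undergo addition–elimination. The acyclic quaternary carbinol of A5 needs its own asymmetric construction.
- Comparison: the use of stoichiometric metal is comparable to the SmI2 step (equal). The end game is shorter than in the chosen plan (better). The stereochemical security at C3 is lower.

Key step: step 13

Assumption: isopropyl 1-thio-β-D-galactopyranoside (IPTG, the commercial thioglycoside of D-galactose), (tributylstannyl)methanol, 4-methoxybenzyl chloride and benzoyl chloride are taken as purchasable.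

Numbering: open-chain compounds 8–18 keep the galactose locants C1–C6; C1′ is the methylene carbon added in step 5 and C7 the carbon added in step 10. Carbocycles 19–28 use the target numbering (ring C1 = galactose C6, C2 = galactose C1, C3 = galactose C2, C4 = galactose C3, C5 = galactose C4, C6 = galactose C5). PMB = 4-methoxybenzyl, TBS = tert-butyldimethylsilyl.

## Route

Step 1
Reactants: 1 isopropyl 1-thio-β-D-galactopyranoside (IPTG)
Product: 3 isopropyl 3,4-O-isopropylidene-1-thio-β-D-galactopyranoside, via 6-O-(2-methoxypropan-2-yl) mixed acetal 2 (not isolated)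
Conditions: Me2C(OMe)2 (excess), CSA (cat.), rt; Et3N; then MeOH/H2O (10:1), 50 °C
Reagents that add atoms: 2,2-dimethoxypropane, COC(C)(C)OC (forms the dioxolane); 2,2-dimethoxypropane, COC(C)(C)OC (second equivalent, held only in the transient mixed acetal 2)
Why: Acid-catalysed transacetalisation should place the dioxolane on the only cis-vicinal diol of the pyranoside (O3 equatorial, O4 axial); the acyclic mixed acetal that forms at O6 is far more labile and is removed by mild solvolysis. No stereocentre is touched.

Step 2
Reactants: 3 isopropyl 3,4-O-isopropylidene-1-thio-β-D-galactopyranoside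
Product: 4 isopropyl 6-O-TBS-3,4-O-isopropylidene-1-thio-β-D-galactopyranoside
Conditions: TBSCl, imidazole, DMF, 0 °C
Reagents that add atoms: tert-butyldimethylsilyl chloride, CC(C)(C)[Si](C)(C)Cl
Why: Silylation should take the primary O6–H in preference to the secondary O2–H, which is flanked by the anomeric centre and the dioxolane.

Step 3
Reactants: 4 isopropyl 6-O-TBS-3,4-O-isopropylidene-1-thio-β-D-galactopyranoside; 5 4-methoxybenzyl chloride
Product: 6 isopropyl 6-O-TBS-3,4-O-isopropylidene-2-O-PMB-1-thio-β-D-galactopyranoside
Conditions: NaH, DMF, 0 °C; then 5, TBAI (cat.), 0 °C → rt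
Reagents that add atoms: none
Why: Williamson etherification of the only free hydroxyl; thioglycoside, acetonide and silyl ether are stable to NaH, and O6 is too remote from O2 for silyl transfer.

Step 4
Reactants: 6 isopropyl 6-O-TBS-3,4-O-isopropylidene-2-O-PMB-1-thio-β-D-galactopyranoside
Product: 7 6-O-TBS-3,4-O-isopropylidene-2-O-PMB-D-galactopyranose (anomeric mixture)
Conditions: NBS, NaHCO3, acetone/H2O (9:1), −15 → 0 °C
Reagents that add atoms: water, O
Why: NBS-mediated thioglycoside hydrolysis: S-bromination, loss of the sulfenyl bromide and capture of the oxocarbenium ion by water. The buffered, near-neutral medium should leave acetonide, PMB ether and silyl ether intact.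

Step 5
Reactants: 7 6-O-TBS-3,4-O-isopropylidene-2-O-PMB-D-galactopyranose
Product: 8 5-hydroxy alkene [C1′H2=C1H; 2-OPMB; 3,4-O-isopropylidene; 5-OH; 6-OTBS; D-galacto]
Conditions: Ph3PCH3Br, n-BuLi, THF, −78 °C → rt, then 40 °C
Reagents that add atoms: methyltriphenylphosphonium bromide, C[P+](c1ccccc1)(c1ccccc1)c1ccccc1.[Br-]
Why: Wittig methylenation of the lactol through its open-chain hydroxy aldehyde (excess ylide) masks C1 as a vinyl group and releases O5 as the only free hydroxyl; C2 keeps its configuration because olefination of the aldehyde is fast. A shift of the silyl group from O6 to the O5 alkoxide would be harmless, since step 6 silylates whichever oxygen is free.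

Step 6
Reactants: 8 5-hydroxy alkene
Product: 9 5,6-bis-silyl ether [C1′H2=C1H; 2-OPMB; 3,4-O-isopropylidene; 5-OTBS; 6-OTBS]
Conditions: TBSOTf, 2,6-lutidine, CH2Cl2, 0 °C
Reagents that add atoms: tert-butyldimethylsilyl trifluoromethanesulfonate, CC(C)(C)[Si](C)(C)OS(=O)(=O)C(F)(F)F
Why: The silyl triflate should silylate the hindered secondary hydroxyl under buffered conditions that leave the acetonide and PMB ether alone.

Step 7
Reactants: 9 5,6-bis-silyl ether
Product: 10 primary alcohol [C1′H2=C1H; 2-OPMB; 3,4-O-isopropylidene; 5-OTBS; 6-OH]
Conditions: HF·pyridine, pyridine, THF, 0 °C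
Reagents that add atoms: none
Why: Buffered HF·pyridine should cleave the primary silyl ether much faster than the secondary one on steric grounds; the acidic fluoride source excludes base-mediated silyl migration.

Step 8
Reactants: 10 primary alcohol
Product: 11 C6 aldehyde [C1′H2=C1H; 2-OPMB; 3,4-O-isopropylidene; 5-OTBS; C6H=O]
Conditions: Dess–Martin periodinane, NaHCO3, CH2Cl2, 0 °C → rt
Reagents that add atoms: none
Why: Dess–Martin oxidation is neutral and non-epimerising for α-silyloxy aldehydes; the aldehyde is used without storage.

Step 9
Reactants: 12 (tributylstannyl)methanol; 5 4-methoxybenzyl chloride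
Product: 13 tributyl[(4-methoxybenzyloxy)methyl]stannane
Conditions: NaH, THF/DMF (4:1), 0 °C; then 5, TBAI (cat.), rt
Reagents that add atoms: none
Why: Williamson etherification of the stannylmethanol gives the precursor of the α-alkoxymethyl anion.

Step 10
Reactants: 11 C6 aldehyde; 13 tributyl[(4-methoxybenzyloxy)methyl]stannane
Product: 15 C6 carbinol (both C6 epimers) [C1′H2=C1H; 2-OPMB; 3,4-O-isopropylidene; 5-OTBS; C6H(OH); C7H2OPMB], via (4-methoxybenzyloxy)methyllithium 14 (not isolated)
Conditions: 13, n-BuLi, THF, −78 °C; then 11, −78 °C; AcOH/THF quench at −78 °C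
Reagents that add atoms: none
Why: Tin–lithium exchange gives the configurationally irrelevant α-alkoxymethyllithium, which adds 1,2 to the aldehyde and forms the C6–C7 bond. The C6 epimers converge in step 11. Low temperature and a cold acidic quench should suppress silyl migration from O5 to the new alkoxide.

Step 11
Reactants: 15 C6 carbinol
Product: 16 keto alkene [C1′H2=C1H; 2-OPMB; 3,4-O-isopropylidene; 5-OTBS; C6=O; C7H2OPMB]
Conditions: Dess–Martin periodinane, NaHCO3, CH2Cl2, rt
Reagents that add atoms: none
Why: Dess–Martin oxidation of the secondary alcohol to the α,α′-dialkoxy ketone under buffered conditions should not epimerise C5.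

Step 12
Reactants: 16 keto alkene
Product: 18 keto aldehyde [C1H=O; 2-OPMB; 3,4-O-isopropylidene; 5-OTBS; C6=O; C7H2OPMB], via terminal vicinal diol 17 (not isolated)
Conditions: OsO4 (cat.), NaIO4, 2,6-lutidine, dioxane/H2O (3:1), rt
Reagents that add atoms: osmium tetroxide, O=[Os](=O)(=O)=O (catalytic oxygen carrier); sodium periodate, [Na+].[O-]I(=O)(=O)=O (terminal oxygen source)
Why: Lemieux–Johnson cleavage: catalytic dihydroxylation of the terminal alkene and periodate scission of the diol give the aldehyde and formaldehyde. Unlike ozone, this oxidant pair leaves the electron-rich PMB rings alone. The aldehyde is carried on crude.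

Step 13
Reactants: 18 keto aldehyde
Product: 19 cyclitol cis-1,2-diol [ring C1: tertiary OH and CH2OPMB; C2: OH; C3: OPMB; C4/C5: cis-acetonide; C6: OTBS; 1-OH and 2-OH cis to each other and to the acetonide oxygens; O3 and O6 on the opposite face]
Conditions: SmI2 (3 equiv), t-BuOH (3 equiv), THF, −78 → −20 °C; aq. NaHCO3/Na2S2O3
Reagents that add atoms: none
Why: Single-electron transfer from divalent samarium reduces the aldehyde and then the ketone to metal-bound ketyls whose carbons couple (or the first ketyl adds to the samarium-activated ketone as the second electron arrives); this forms the C1–C2 bond and a diolate of trivalent samarium that t-BuOH and the work-up protonate. The closest known reaction type is the SmI2 pinacol cyclisation of carbohydrate-derived 1,6-dialdehydes and keto aldehydes to cis-cyclohexane-1,2-diols. The cyclohexane ring closes in a 6-exo-trig mode, the C2 ketyl carbon attacking the C1 carbonyl carbon while that oxygen stays outside the ring. C1 and C2 are both set here: the hydroxyls come out cis because both oxygens are held on samarium in the bond-forming transition state, and this bridged unit forms anti to the α-oxygens on C3 and C6 to avoid dipole and steric repulsion with the neighbouring C–O bonds. The galactose chain places O3 and O6 on the same face of the forming ring, so both preferences point the same way (matched case), and the cis-fused 4,5-acetonide folds the chain so that the two ends can meet. The step needs chemoselectivity for C–C coupling over reductive cleavage of the α-C–O bonds and over simple carbonyl reduction; ether rather than ester α-substituents, low temperature and the fast intramolecular closure should secure it. Using 18 directly from step 12 keeps the centre α to the aldehyde from epimerising.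

Step 14
Reactants: 19 cyclitol cis-1,2-diol
Product: 20 2-O-acetate [C1: free tertiary OH; C2: OAc; otherwise as 19]
Conditions: Ac2O, pyridine, DMAP (cat.), CH2Cl2, 0 °C
Reagents that add atoms: acetic anhydride, CC(=O)OC(C)=O
Why: Acylation should occur at the secondary O2–H only, because the tertiary O1–H is far slower on steric grounds.

Step 15
Reactants: 20 2-O-acetate
Product: 21 4,5-diol [C1: OH; C2: OAc; C3: OPMB; C4, C5: cis-OH; C6: OTBS; C7H2OPMB]
Conditions: AcOH/H2O (4:1), 55 °C
Reagents that add atoms: none
Why: Acid-catalysed hydrolysis of the cis-fused dioxolane in a weak acid that should spare the PMB ethers, the hindered secondary silyl ether and the acetate; the acetate has no free secondary neighbour to migrate to.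

Step 16
Reactants: 21 4,5-diol
Product: 22 4,5-cyclic thionocarbonate
Conditions: TCDI, toluene, 80 °C
Reagents that add atoms: 1,1′-thiocarbonyldiimidazole, S=C(n1ccnc1)n1ccnc1
Why: First stage of the Corey–Winter olefination: only the cis-4,5-diol can close a five-membered thionocarbonate, and the tertiary O1–H does not react.

Step 17
Reactants: 22 4,5-cyclic thionocarbonate
Product: 23 cyclohexene [C1: OH, CH2OPMB; C2: OAc; C3: OPMB; C4=C5; C6: OTBS]
Conditions: 1,3-dimethyl-2-phenyl-1,3,2-diazaphospholidine, THF, 40 °C
Reagents that add atoms: none
Why: Corey–Winter olefination in its mild diazaphospholidine variant: desulfurisation to the dioxolanylidene and stereospecific cycloreversion with loss of CO2 give the cis ring alkene. The low temperature protects the acetate and the allylic ethers.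

Step 18
Reactants: 23 cyclohexene
Product: 24 triol [C1: OH, CH2OH; C2: OAc; C3: OH; C4=C5; C6: OTBS]
Conditions: DDQ, CH2Cl2/pH 7 buffer (10:1), 0 °C → rt
Reagents that add atoms: none
Why: Oxidative cleavage of both PMB ethers (hydride abstraction by DDQ, hydrolysis of the oxocarbenium ion). The wet buffered medium should favour hydrolysis over acetal closure onto O1–H, and short exposure at 0 °C should keep the freed allylic alcohol from being oxidised.

Step 19
Reactants: 24 triol; 25 benzoyl chloride (two equivalents in all, one for each hydroxyl)
Product: 26 3,7-dibenzoate [C1: OH, CH2OBz; C2: OAc; C3: OBz; C4=C5; C6: OTBS]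
Conditions: 25 (2.2 equiv), pyridine, DMAP (cat.), CH2Cl2, 0 °C → rt
Reagents that add atoms: benzoyl chloride (the second equivalent of 25), O=C(Cl)c1ccccc1
Why: Double O-acylation through the N-acylpyridinium ion: one equivalent of 25 esterifies the primary O7–H and a second the secondary allylic O3–H, so both benzoyl groups of 26 come from the acyl chloride. The tertiary O1–H should stay free at this stoichiometry and temperature, and the low temperature should keep the O2 acetate in place until O3 is capped.

Step 20
Reactants: 26 3,7-dibenzoate
Product: 27 allylic alcohol [C1: OH, CH2OBz; C2: OAc; C3: OBz; C4=C5; C6: OH]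
Conditions: HF·pyridine, THF/pyridine, 0 °C → rt
Reagents that add atoms: none
Why: Fluoride-mediated desilylation under mildly acidic buffering, which should not trigger acyl migration to the new hydroxyl.

Step 21
Reactants: 27 allylic alcohol
Product: 28 2-O-acetylzeylenone (target)
Conditions: IBX, DMSO, rt
Reagents that add atoms: none
Why: IBX oxidises the secondary allylic alcohol to the enone and converts 1,2-diols into α-ketols without C–C cleavage; the neutral medium protects the base-labile γ-acyloxy enone, and C1–C3 are untouched.

## Compound list

1 | isopropyl 1-thio-β-D-galactopyranoside (IPTG) | CC(C)S[C@H]1[C@H](O)[C@@H](O)[C@@H](O)[C@@H](CO)O1 | starting material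
2 | isopropyl 3,4-O-isopropylidene-6-O-(2-methoxypropan-2-yl)-1-thio-β-D-galactopyranoside (formed in situ) | CC(C)S[C@H]1[C@H](O)[C@H]2OC(C)(C)O[C@H]2[C@@H](COC(C)(C)OC)O1 | intermediate
3 | isopropyl 3,4-O-isopropylidene-1-thio-β-D-galactopyranoside | CC(C)S[C@H]1[C@H](O)[C@H]2OC(C)(C)O[C@H]2[C@@H](CO)O1 | intermediate
4 | isopropyl 6-O-TBS-3,4-O-isopropylidene-1-thio-β-D-galactopyranoside | CC(C)S[C@H]1[C@H](O)[C@H]2OC(C)(C)O[C@H]2[C@@H](CO[Si](C)(C)C(C)(C)C)O1 | intermediate
5 | 4-methoxybenzyl chloride | COc1ccc(CCl)cc1 | starting material
6 | isopropyl 6-O-TBS-3,4-O-isopropylidene-2-O-PMB-1-thio-β-D-galactopyranoside | CC(C)S[C@H]1[C@H](OCc3ccc(OC)cc3)[C@H]2OC(C)(C)O[C@H]2[C@@H](CO[Si](C)(C)C(C)(C)C)O1 | intermediate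
7 | 6-O-TBS-3,4-O-isopropylidene-2-O-PMB-D-galactopyranose (anomeric mixture) | OC1[C@H](OCc3ccc(OC)cc3)[C@H]2OC(C)(C)O[C@H]2[C@@H](CO[Si](C)(C)C(C)(C)C)O1 | intermediate
8 | 5-hydroxy alkene (C1′H2=C1H; 2-OPMB; 3,4-O-isopropylidene; 5-OH; 6-OTBS; D-galacto) | C=C[C@H](OCc1ccc(OC)cc1)[C@H]2OC(C)(C)O[C@H]2[C@H](O)CO[Si](C)(C)C(C)(C)C | intermediate
9 | 5,6-bis-silyl ether (5-OTBS; 6-OTBS; otherwise as 8) | C=C[C@H](OCc1ccc(OC)cc1)[C@H]2OC(C)(C)O[C@H]2[C@H](O[Si](C)(C)C(C)(C)C)CO[Si](C)(C)C(C)(C)C | intermediate
10 | primary alcohol (5-OTBS; 6-OH) | C=C[C@H](OCc1ccc(OC)cc1)[C@H]2OC(C)(C)O[C@H]2[C@H](O[Si](C)(C)C(C)(C)C)CO | intermediate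
11 | C6 aldehyde (5-OTBS; C6H=O) | C=C[C@H](OCc1ccc(OC)cc1)[C@H]2OC(C)(C)O[C@H]2[C@H](O[Si](C)(C)C(C)(C)C)C=O | intermediate
12 | (tributylstannyl)methanol | CCCC[Sn](CCCC)(CCCC)CO | starting material
13 | tributyl[(4-methoxybenzyloxy)methyl]stannane | CCCC[Sn](CCCC)(CCCC)COCc1ccc(OC)cc1 | intermediate
14 | (4-methoxybenzyloxy)methyllithium (formed in situ) | [Li]COCc1ccc(OC)cc1 | intermediate
15 | C6 carbinol, both C6 epimers (C6H(OH); C7H2OPMB) | C=C[C@H](OCc1ccc(OC)cc1)[C@H]2OC(C)(C)O[C@H]2[C@H](O[Si](C)(C)C(C)(C)C)C(O)COCc1ccc(OC)cc1 | intermediate
16 | keto alkene (C6=O; C7H2OPMB) | C=C[C@H](OCc1ccc(OC)cc1)[C@H]2OC(C)(C)O[C@H]2[C@H](O[Si](C)(C)C(C)(C)C)C(=O)COCc1ccc(OC)cc1 | intermediate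
17 | terminal vicinal diol, both C1 epimers (C1′H2OH; C1H(OH); formed in situ) | OCC(O)[C@H](OCc1ccc(OC)cc1)[C@H]2OC(C)(C)O[C@H]2[C@H](O[Si](C)(C)C(C)(C)C)C(=O)COCc1ccc(OC)cc1 | intermediate
18 | keto aldehyde (C1H=O; 2-OPMB; 3,4-O-isopropylidene; 5-OTBS; C6=O; C7H2OPMB) | O=C[C@H](OCc1ccc(OC)cc1)[C@H]1OC(C)(C)O[C@H]1[C@H](O[Si](C)(C)C(C)(C)C)C(=O)COCc1ccc(OC)cc1 | intermediate
19 | cyclitol cis-1,2-diol (1-OH and 2-OH cis to each other and to the 4,5-acetonide; 3-OPMB and 6-OTBS on the other face; C7H2OPMB on C1) | O[C@H]1[C@H](OCc2ccc(OC)cc2)[C@H]2OC(C)(C)O[C@H]2[C@H](O[Si](C)(C)C(C)(C)C)[C@]1(O)COCc1ccc(OC)cc1 | intermediate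
20 | 2-O-acetate of 19 | CC(=O)O[C@H]1[C@H](OCc2ccc(OC)cc2)[C@H]2OC(C)(C)O[C@H]2[C@H](O[Si](C)(C)C(C)(C)C)[C@]1(O)COCc1ccc(OC)cc1 | intermediate
21 | 4,5-cis-diol | CC(=O)O[C@H]1[C@H](OCc2ccc(OC)cc2)[C@@H](O)[C@@H](O)[C@H](O[Si](C)(C)C(C)(C)C)[C@]1(O)COCc1ccc(OC)cc1 | intermediate
22 | 4,5-cyclic thionocarbonate | CC(=O)O[C@H]1[C@H](OCc2ccc(OC)cc2)[C@H]2OC(=S)O[C@H]2[C@H](O[Si](C)(C)C(C)(C)C)[C@]1(O)COCc1ccc(OC)cc1 | intermediate
23 | cyclohexene (C4=C5; 3-OPMB; 6-OTBS; 2-OAc; 1-OH; C7H2OPMB) | CC(=O)O[C@H]1[C@H](OCc2ccc(OC)cc2)C=C[C@H](O[Si](C)(C)C(C)(C)C)[C@]1(O)COCc1ccc(OC)cc1 | intermediate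
24 | triol (1-OH; 3-OH; C7H2OH; 2-OAc; 6-OTBS) | CC(=O)O[C@H]1[C@H](O)C=C[C@H](O[Si](C)(C)C(C)(C)C)[C@]1(O)CO | intermediate
25 | benzoyl chloride | O=C(Cl)c1ccccc1 | starting material
26 | 3,7-dibenzoate (6-OTBS) | CC(=O)O[C@H]1[C@H](OC(=O)c2ccccc2)C=C[C@H](O[Si](C)(C)C(C)(C)C)[C@]1(O)COC(=O)c1ccccc1 | intermediate
27 | allylic alcohol (6-OH) | CC(=O)O[C@H]1[C@H](OC(=O)c2ccccc2)C=C[C@H](O)[C@]1(O)COC(=O)c1ccccc1 | intermediate
28 | 2-O-acetylzeylenone, [(1S,5R,6S)-6-acetoxy-5-benzoyloxy-1-hydroxy-2-oxocyclohex-3-en-1-yl]methyl benzoate | CC(=O)O[C@H]1[C@H](OC(=O)c2ccccc2)C=CC(=O)[C@]1(O)COC(=O)c1ccccc1 | target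

## Step count and least certain steps

Total step count: 21 (20 on the main line plus the one-step preparation of stannane 13). Longest linear sequence: 20 steps (1 → 28 through steps 1–8 and 10–21).

Step 13 (key step). Most likely failure: reductive cleavage of the C–O bonds α to the carbonyls or plain carbonyl reduction competing with coupling, and erosion of facial selectivity if the folded chain cannot place both carbonyls anti to their α-oxygens. Fallback: set out from 16. Methylenation of the ketone (Ph3PCH3Br, KN(SiMe3)2, THF) should give the diene F1. Ring-closing metathesis with the second-generation Grubbs catalyst RuCl2(=CHPh)(PCy3)(H2IMes) in CH2Cl2 at 40 °C should close the C1=C2 cyclohexene F2. Dihydroxylation with catalytic OsO4 and N-methylmorpholine N-oxide should add anti to the two allylic ethers on C3 and C6 and return to the route at 19.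

Step 10. Most likely failure: migration of the silyl group from O5 to the newly formed C6 alkoxide, enolisation of the α-silyloxy aldehyde, or rearrangement of the α-alkoxymethyllithium before it adds. Fallback: set out from 11. Addition of (iPrO)Me2SiCH2MgCl should give the β-hydroxysilane F3. Tamao oxidation (H2O2, KF, KHCO3, THF/MeOH) should give the 6,7-diol F4. Regioselective alkylation of the primary hydroxyl through the stannylene acetal (Bu2SnO, toluene, reflux; then 5, CsF, DMF) returns to the route at 15.

Step 5. Most likely failure: base-induced epimerisation at C2 or β-elimination of the C3 oxygen in the open-chain aldehyde, aggravated by a low proportion of the open form in the bicyclic lactol. Fallback: set out from 7. The much less basic Me3SiCH2MgCl should add to the lactol to give the β-hydroxysilane diol F5. Peterson elimination with KH in THF returns to the route at 8.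

Step 15. Most likely failure: incomplete hydrolysis of the hindered cis-fused dioxolane under acid weak enough to spare the PMB ethers, with loss of PMB or silyl groups once the acid is strengthened. Fallback: set out from 20 and change the order of events. DDQ in wet CH2Cl2 should give the acetonide triol F6, and benzoylation with two equivalents of 25 and pyridine the dibenzoate acetonide F7. Stronger acid (TFA/H2O, CH2Cl2, 0 °C) can then be used to reach the dibenzoate diol F8. TCDI gives the thionocarbonate F9, and the diazaphospholidine of step 17 returns to the route at 26. In this order the oxidative deprotection also never meets an allylic ether.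

Step 20. Most likely failure: slow cleavage of the hindered allylic silyl ether, and acyl migration towards O6 if more basic fluoride has to be used. Fallback: set out from 23 and desilylate before any benzoate is present. Bu4NF buffered with AcOH should give the allylic alcohol F10, and IBX the bis-PMB enone F11. DDQ then gives the enone triol F12, and benzoylation with two equivalents of 25 in pyridine at 0 °C returns to the route at 28.

## Further compounds

F1 | step 13 | diene (C6=CH2 in place of the ketone of 16) | C=C[C@H](OCc1ccc(OC)cc1)[C@H]2OC(C)(C)O[C@H]2[C@H](O[Si](C)(C)C(C)(C)C)C(=C)COCc1ccc(OC)cc1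
F2 | step 13 | cyclohexene with ring C1=C2 (3-OPMB; 4,5-acetonide; 6-OTBS; C7H2OPMB on C1) | C1=C(COCc3ccc(OC)cc3)[C@@H](O[Si](C)(C)C(C)(C)C)[C@@H]2OC(C)(C)O[C@@H]2[C@H]1OCc1ccc(OC)cc1
F3 | step 10 | β-hydroxysilane, both C6 epimers (C6H(OH)–CH2SiMe2OiPr) | C=C[C@H](OCc1ccc(OC)cc1)[C@H]2OC(C)(C)O[C@H]2[C@H](O[Si](C)(C)C(C)(C)C)C(O)C[Si](C)(C)OC(C)C
F4 | step 10 | 6,7-diol, both C6 epimers | C=C[C@H](OCc1ccc(OC)cc1)[C@H]2OC(C)(C)O[C@H]2[C@H](O[Si](C)(C)C(C)(C)C)C(O)CO
F5 | step 5 | β-hydroxysilane diol, both C1 epimers (Me3SiCH2–C1H(OH); 5-OH; 6-OTBS) | C[Si](C)(C)CC(O)[C@H](OCc1ccc(OC)cc1)[C@H]2OC(C)(C)O[C@H]2[C@H](O)CO[Si](C)(C)C(C)(C)C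
F6 | step 15 | acetonide triol (1-OH; 3-OH; C7H2OH; 2-OAc; 6-OTBS) | CC(=O)O[C@H]1[C@H](O)[C@H]2OC(C)(C)O[C@H]2[C@H](O[Si](C)(C)C(C)(C)C)[C@]1(O)CO
F7 | step 15 | acetonide 3,7-dibenzoate | CC(=O)O[C@H]1[C@H](OC(=O)c3ccccc3)[C@H]2OC(C)(C)O[C@H]2[C@H](O[Si](C)(C)C(C)(C)C)[C@]1(O)COC(=O)c1ccccc1
F8 | step 15 | 4,5-diol 3,7-dibenzoate | CC(=O)O[C@H]1[C@H](OC(=O)c2ccccc2)[C@@H](O)[C@@H](O)[C@H](O[Si](C)(C)C(C)(C)C)[C@]1(O)COC(=O)c1ccccc1
F9 | step 15 | 4,5-thionocarbonate 3,7-dibenzoate | CC(=O)O[C@H]1[C@H](OC(=O)c3ccccc3)[C@H]2OC(=S)O[C@H]2[C@H](O[Si](C)(C)C(C)(C)C)[C@]1(O)COC(=O)c1ccccc1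
F10 | step 20 | bis-PMB allylic alcohol (6-OH) | CC(=O)O[C@H]1[C@H](OCc2ccc(OC)cc2)C=C[C@H](O)[C@]1(O)COCc1ccc(OC)cc1
F11 | step 20 | bis-PMB enone | CC(=O)O[C@H]1[C@H](OCc2ccc(OC)cc2)C=CC(=O)[C@]1(O)COCc1ccc(OC)cc1
F12 | step 20 | enone triol (1-OH; 3-OH; C7H2OH; 2-OAc) | CC(=O)O[C@H]1[C@H](O)C=CC(=O)[C@]1(O)CO
A1 | alternative 1 | (1-hydroxycyclohexa-2,5-dien-1-yl)methyl benzoate | OC1(COC(=O)c2ccccc2)C=CCC=C1
A2 | alternative 1 | (2-hydroxy-7-oxabicyclo[4.1.0]hept-3-en-2-yl)methyl benzoate, hydroxyl cis to the epoxide | O[C@]1(COC(=O)c2ccccc2)C=CC[C@@H]2O[C@H]12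
A3 | alternative 2 | manno-configured 2-C-(silyloxymethyl)-2,3-O-isopropylidene γ-lactone with a 2-(phenylsulfinyl)ethyl chain on C3 (ring numbering of the target) | CC1(C)O[C@H]2[C@@H](CCS(=O)c3ccccc3)OC(=O)[C@]2(O1)CO[Si](C)(C)C(C)(C)C
A4 | alternative 2 | 3-hydroxy enone with C1,C2 acetonide and C7 silyl ether | CC1(C)O[C@H]2[C@H](O)C=CC(=O)[C@]2(O1)CO[Si](C)(C)C(C)(C)C
A5 | alternative 3 | (Z)-β-iodo enone aldehyde with C1,C2 acetonide and C7 benzoate | O=C[C@@H]1OC(C)(C)O[C@]1(COC(=O)c2ccccc2)C(=O)/C=C\I
A6 | alternative 3 | 3-hydroxy enone with C1,C2 acetonide and C7 benzoate | CC1(C)O[C@H]2[C@H](O)C=CC(=O)[C@]2(O1)COC(=O)c1ccccc1
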